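**Assumption:** (6S)-2-methyl-6-[(1R)-4-methylcyclohexa-2,4-dien-1-yl]hept-2-en-4-one (α-turmerone), the major constituent of turmeric oil, is bought as the natural isolate. The C6-OH of diol 3 is assumed to silylate preferentially over the C3-OH, which is flanked by the branched C4 side chain.

**Ring numbering used below.** C1 bears the methyl, C1=C2 is the ring alkene, C3 carries O-aryl in the target, C4 carries the side chain, C5 is CH2, and C6 is the carbinol. C7 is the side-chain CH(CH3).

## Retrosynthesis
1. The curcuminoid enol disconnects by a boron-mediated Pabon aldol condensation into feruloylacetone (from vanillin and acetylacetone) and the aryl-ether aldehyde 8.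
2. Aldehyde 8 comes from vanillin and a C3 allylic carbonate by Pd-catalysed allylic etherification with net retention. The carbonate comes from the cis-1,4-diol, with the less hindered C6-OH masked as a silyl ether.
3. The cis-1,4-diol comes from the bicyclic endoperoxide. The only new ring in the synthesis, the 1,2-dioxine, forms by a singlet-oxygen [4+2] cycloaddition onto the cyclohexadiene of α-turmerone, anti to the C4 side chain.
4. C4 and C7 are carried by α-turmerone. C3 and C6 are set by the face selectivity of the cycloaddition.

## Route

**Step 1**
Reactants: 1 (α-turmerone)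
Product: 2 (bicyclic endoperoxide; O–O bridges C3 and C6, anti to the side chain; C1=C2 alkene retained)
Conditions: ³O₂, TPP (cat.), visible light, CH₂Cl₂, 0 °C
Reagents that add atoms: O₂ (O=O)
Why: Singlet oxygen undergoes a suprafacial hetero-Diels–Alder [4+2] with the 1,3-cyclohexadiene. It approaches the face anti to the C4 side chain, so both new C–O bonds are cis to each other and trans to the side chain. The enone alkene is electron-poor and inert.

**Step 2**
Reactants: 2
Product: 3 (cis-1,4-diol; C3-OH and C6-OH both trans to the C4 side chain)
Conditions: thiourea, MeOH, 25 °C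
Reagents that add atoms: none
Why: Thiourea reductively cleaves the O–O bond (peroxide reduction) without touching the alkene or the enone. Both C–O bonds keep their configuration.

**Step 3**
Reactants: 3
Product: 4 (C6-O-TBDPS ether; C3-OH free)
Conditions: TBDPSCl (1.05 equiv), imidazole, DMF, 0 °C → rt
Reagents that add atoms: TBDPSCl, CC(C)(C)[Si](Cl)(c1ccccc1)c1ccccc1
Why: Bulky silyl chloride silylation discriminates on sterics. C6-OH lies between an sp² carbon and a CH2, whereas C3-OH sits next to the branched C4 bearing the side chain. No stereocenter is touched.

**Step 4**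
Reactants: 4
Product: 5 (C3 methyl carbonate)
Conditions: ClCO₂Me, pyridine, DMAP (cat.), CH₂Cl₂, 0 °C → rt
Reagents that add atoms: methyl chloroformate, COC(Cl)=O
Why: Acylation of the remaining secondary allylic OH creates the leaving group for Pd-π-allyl chemistry, with no change at the carbinol carbon.

**Step 5**
Reactants: 5, 6 (vanillin)
Product: 7 (C3 aryl ether of vanillin, C6-OTBDPS)
Conditions: Pd(PPh₃)₄ (5 mol%), THF, 50 °C
Reagents that add atoms: none (vanillin is reactant 6)
Why: This is a Tsuji–Trost allylic etherification. Pd(0) ionises anti to the carbonate, and the phenoxide attacks the π-allyl anti to Pd at the less substituted secondary terminus C3. Double inversion gives net retention, so the C3–O bond stays trans to the side chain.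

**Step 6**
Reactants: 7
Product: 8 (free C6-OH aldehyde)
Conditions: TBAF, AcOH (buffered), THF, 25 °C
Reagents that add atoms: none
Why: Fluoride removes the silyl ether. Buffering with AcOH avoids base-mediated aldol or Michael side reactions of the ketone and enone. C6 is not involved.

**Step 7** (convergent partner)
Reactants: 6 (vanillin), 9 (acetylacetone)
Product: 10 (feruloylacetone)
Conditions: B₂O₃, B(OBu)₃, n-BuNH₂ (cat.), EtOAc, 40–60 °C; then aq. HCl
Reagents that add atoms: none
Why: The boron-chelated acetylacetone is a Pabon-type Knoevenagel/aldol nucleophile. With excess acetylacetone the reaction stops at mono-condensation at one methyl group.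

**Step 8**
Reactants: 8, 10
Product: 11 (target, isolated as the enol tautomer)
Conditions: 10 + B₂O₃, EtOAc, 40 °C; then 8, B(OBu)₃, n-BuNH₂, 40 °C; then aq. citric acid/MeOH, 40 °C
Reagents that add atoms: none
Why: Boron-templated aldol condensation of the free acetyl CH₃ of 10 with the aryl aldehyde 8 gives the (E)-enone. Mild acid cleaves the boron chelate. C3, C4, C6 and C7 are remote from the reacting centres, and C7 is β to the ketone so it cannot epimerise.

## Checks
- **Target match:** The cyclohexene has 1-Me, 1,2-alkene, 3-OAr, 4-side chain and 6-OH.
  - Ring descriptors in the target SMILES: C3 = R, C4 = R, C6 = S, C7 = S.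
  - From that SMILES, both O atoms are on the same face and the side chain is on the opposite face.
  - Starting from α-turmerone (ring C4 = R, side chain C7 = S), Step 1 delivers exactly this arrangement.
- **Atom balance:** 8 + 10 − H₂O = 11. All other steps are either reagent additions or removals.
- **Functional groups:**
  - The enone, ring alkene and aryl aldehyde survive Steps 2–6.
  - The enone and alkene survive the peroxide reduction.
  - Only the allylic C3 carbonate ionises under Pd. The silyl ether is not a leaving group.
  - Boron-complex cleavage is run under mild acid to protect the allylic ether.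
- **Stereocenters:** C4 and C7 come from α-turmerone and are never touched. C3 and C6 are set in Step 1 and retained through Steps 2–6.

## Compound list
1 | α-turmerone, (6S)-2-methyl-6-[(1R)-4-methylcyclohexa-2,4-dien-1-yl]hept-2-en-4-one | C1=CC(C)=CC[C@@H]1[C@@H](C)CC(=O)C=C(C)C | starting material
2 | bicyclic endoperoxide of 1 | O2[C@H]1C=C(C)[C@@H](O2)C[C@@H]1[C@@H](C)CC(=O)C=C(C)C | intermediate
3 | cis-1,4-diol (C3-OH, C6-OH) | O[C@H]1C=C(C)[C@@H](O)C[C@@H]1[C@@H](C)CC(=O)C=C(C)C | intermediate
4 | C6-O-TBDPS diol | O[C@H]1C=C(C)[C@@H](O[Si](c2ccccc2)(c2ccccc2)C(C)(C)C)C[C@@H]1[C@@H](C)CC(=O)C=C(C)C | intermediate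
5 | C3 methyl carbonate of 4 | COC(=O)O[C@H]1C=C(C)[C@@H](O[Si](c2ccccc2)(c2ccccc2)C(C)(C)C)C[C@@H]1[C@@H](C)CC(=O)C=C(C)C | intermediate
6 | vanillin | COc1cc(C=O)ccc1O | starting material
7 | aryl ether, C6-OTBDPS | COc1cc(C=O)ccc1O[C@H]3C=C(C)[C@@H](O[Si](c4ccccc4)(c4ccccc4)C(C)(C)C)C[C@@H]3[C@@H](C)CC(=O)C=C(C)C | intermediate
8 | aryl ether aldehyde, free C6-OH | COc1cc(C=O)ccc1O[C@H]3C=C(C)[C@@H](O)C[C@@H]3[C@@H](C)CC(=O)C=C(C)C | intermediate
9 | acetylacetone | CC(=O)CC(C)=O | starting material
10 | feruloylacetone | COc1cc(/C=C/C(=O)CC(C)=O)ccc1O | intermediate
11 | bisabolocurcumin ether | COc1cc(/C=C/C(=O)/C=C(O)/C=C/c2ccc(O[C@H]3C=C(C)[C@@H](O)C[C@@H]3[C@@H](C)CC(=O)C=C(C)C)c(OC)c2)ccc1O | target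

## Totals
Total steps: 8. Longest linear sequence: 7 (Steps 1–6 and 8, from 1).

## Three steps most likely to fail
1. **Step 3 (regioselective silylation).** C3-OH and C6-OH may not differ enough, giving regioisomer mixtures.
   - *Fallback:* Change the approach by opening endoperoxide 2 with Et₃N (Kornblum–DeLaMare) to the γ-hydroxy-enone. Aryl-etherify C3 by Pd allylation, then reduce the C6 ketone with NaBH₄/CeCl₃. Invert C6 by Mitsunobu (p-nitrobenzoic acid) and hydrolyse.
2. **Step 5 (Pd etherification).** The C3 carbonate is hindered by the adjacent C4 substituent, and β-hydride elimination to the diene or loss of retention are possible.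
   - *Fallback:* Oxidise the free C3-OH of 4 to the enone with MnO₂, then reduce with NaBH₄/CeCl₃ to give the C3-epimer, with OH cis to the side chain. Mitsunobu reaction with vanillin then inverts it to the required trans aryl ether.
3. **Step 8 (Pabon condensation).** The side-chain ketone can undergo competing aldol or amine condensation, and the allylic ether and alcohol may ionise on boron decomplexation.
   - *Fallback:* Change the bond-forming order. Condense 8 with acetone to the styryl methyl ketone, then do a Claisen-type acylation of its enolate with TBS-feruloyl chloride, and remove the TBS group.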